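The rate constants were chosen freely; the flask was simulated.

Which flask ends with the longer chains, green or grey, if the average counts every chain begun, living or dead?

all flasks: transfer agent 0.0900 M; initiator 15 mM; impurity 7.2 mM; time 4.0 d

|  | free monomer |
|---|---|
| green | 3.0 M |
| grey | 2.0 M |

    initiator + impurity → spent initiator A (k1 = 640 M⁻¹ h⁻¹)
    2 living end → dead end B (k2 = 110 M⁻¹ h⁻¹)
    living end + transfer agent → dead chain (k3 = 0.26 M⁻¹ h⁻¹)
    free monomer + initiator → living end + monomer in chains (k4 = 0.82 M⁻¹ h⁻¹)
    free monomer + living end → monomer in chains + living end, rate k5*[living end]*[free monomer] (k5 = 7.8 M⁻¹ h⁻¹)

* which of the two ends with the longer chains by the average number of monomer units in a chain (chains begun, living or dead) ("neither" if they lie within 10%) (green / grey / neither)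
* average number of monomer units in a chain (chains begun, living or dead) at the end, green
* average number of monomer units in a chain (chains begun, living or dead) at the end, grey

- two of one species on the left: rate k times its square, two consumed each time
- the average divides the monomer in chains by the number of chains begun, living and dead together
- run time (green): 4.0 d

**What becomes of the initiator?** It goes two ways: with impurity to spent initiator A, or with free monomer to a living end, which is a chain begun. In green, with the other concentrations held at their charge, its half-life by the impurity step alone, 0.15 h, is far shorter than the half-life of free monomer by the initiation step alone, 2.3 d, so I hold free monomer at its charge during this start.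

**Do you need the clock?** No. Divide the impurity step's rate by the monomer step's: initiator and time cancel, leaving [impurity]/s. Here s is the break-even impurity, the impurity level at which the two ways run equally fast: free monomer times 0.82 M⁻¹ h⁻¹ divided by 640 M⁻¹ h⁻¹. That makes s 3.84 mM in green and 2.56 mM in grey. The inverse ratio of the constants, 780, is the selectivity factor.

**How many chains, then?** Call the chains begun C. While they begin, impurity falls by the factor e^(−C/s). Initiator exceeds impurity, so I let it run out, and C is the initiator charge less the impurity used. Solving this by repeated substitution gives C = 8.58 mM in green and 8.11 mM in grey.

**But that counts chains, not length. What of the monomer in chains?** The two C differ by a factor of just 1.06, so I take about equal living ends and the same fraction of free monomer used in each flask. Length then goes as monomer charge over C, and green should beat grey by a factor of 1.42, which is outside the margin. I stop at this ratio.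

The forecast says green, with 51.5 (49 to 54) for green and 36.3 (34.5 to 38) for grey. Its grounds for the start are that “Impurity and monomer compete for initiator”, and its chain counts, about 8.56 mM for green and 8.1 mM for grey, lie close to mine.

The simulation gives green: 53.3 units in green and 38.4 in grey, a factor of 1.39.

In green, with 0% of the initiator left, 0.00644 M of spent initiator A leaves 8.56 mM of chains begun, against the reckoned 8.58 mM. The neighbouring flask is green with impurity cut to 0.0043 M. Its free monomer charge is green's, so s stays 3.84 mM, and the same reckoning gives C = 10.9 mM, more chains than green, with 5.79% of its impurity left. That neighbour ends with 5.6% of its impurity and 0.00406 M of spent initiator A, and 84% of its free monomer remains. Its chains average 44.9 units, fewer than green's 53.3.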